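**Plan**

- Positions follow germacrane numbering (lactone O on C6, C7–C11(C13)–C12=O, OAc on C3 and C9). C9 is a secondary allylic carbinol bonded directly to C10 of the Z C1=C10 alkene in the ten-membered ring, which is fused to the γ-lactone only through C6–C7. The carbocycle is therefore cut at C9–C10 into a C9 aldehyde and a C10 (Z)-iodoalkene.
- Further cuts, in retrosynthetic order: the two O-acetyl groups; C1=C10 (iodoethylidene Wittig on a C1 aldehyde); C3–C4 (Ni/Cr coupling of a C4 (Z)-iodoalkene with a C3 aldehyde); C4=C5 (the same Wittig on a C5 aldehyde); C11–C13 (enolate methylation) and C7–C8 (vinyl conjugate addition) on a butenolide.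
- Forward: the γ-lactone is made first from (S)-5-(hydroxymethyl)furan-2(5H)-one, the chain is grown C5 → C4 → C3–C1 → C10, the C7 vinyl group becomes the C9 aldehyde, the ten-membered ring is closed last, and both hydroxyls are acetylated.
- Stereochemistry: C6 from the butenolide; C7 by conjugate addition anti to the C6 substituent; C11 by methylation and kinetic reprotonation anti to the C7 vinyl group; C3 by CBS reduction; C9 in the ring closure under substrate control; both Z alkenes from (Z)-iodoalkenes that couple with retention.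
- Remark: O3 is carried as a TBS ether up to the ring closure, because a β-acetoxy aldehyde would eliminate in the second Wittig step; the ring-closure product is therefore the 3-O-TBS 9-alcohol and both acetates go on at the end.

Key step: step 17

**Route**

Step 1
Reactants: 1 (S)-5-(hydroxymethyl)furan-2(5H)-one
Product: 2 (S)-5-{[(tert-butyldiphenylsilyl)oxy]methyl}furan-2(5H)-one
Conditions: TBDPSCl, imidazole, CH2Cl2, 0 °C → rt
Reagents that add atoms: tert-butyl(chloro)diphenylsilane, CC(C)(C)[Si](Cl)(c1ccccc1)c1ccccc1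
Why: Silylation of the primary alcohol; the bulky silyloxymethyl group at C6 will shield one face of the butenolide in step 2.

Step 2
Reactants: 2 (S)-5-{[(tert-butyldiphenylsilyl)oxy]methyl}furan-2(5H)-one
Product: 4 (4R,5S)-5-{[(tert-butyldiphenylsilyl)oxy]methyl}-4-vinyldihydrofuran-2(3H)-one, via silyl ketene acetal 3 (not isolated)
Conditions: CH2=CHMgBr, CuBr·SMe2 (20 mol %), TMSCl, THF, −78 °C; aq. NH4Cl
Reagents that add atoms: vinylmagnesium bromide, C=C[Mg]Br
Why: Copper-catalysed, TMSCl-accelerated conjugate addition in which the vinyl group (C8–C9) should enter C7 anti to the C6 silyloxymethyl group, setting the 6,7-trans relationship; the silyl ketene acetal 3 is hydrolysed on work-up.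

Step 3
Reactants: 4 (4R,5S)-5-{[(tert-butyldiphenylsilyl)oxy]methyl}-4-vinyldihydrofuran-2(3H)-one
Product: 6 (3S,4S,5S)-5-{[(tert-butyldiphenylsilyl)oxy]methyl}-3-methyl-4-vinyldihydrofuran-2(3H)-one, via lithium enolate 5 (not isolated)
Conditions: LiHMDS, THF, −78 °C; MeI, −78 → −40 °C
Reagents that add atoms: iodomethane, CI
Why: Lactone enolate alkylation in which iodomethane should approach anti to the adjacent C7 vinyl group, so the methyl (C13) is placed trans to vinyl, i.e. the C11 epimer of what is needed, which step 4 inverts.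

Step 4
Reactants: 6 (3S,4S,5S)-5-{[(tert-butyldiphenylsilyl)oxy]methyl}-3-methyl-4-vinyldihydrofuran-2(3H)-one
Product: 8 (3R,4S,5S)-5-{[(tert-butyldiphenylsilyl)oxy]methyl}-3-methyl-4-vinyldihydrofuran-2(3H)-one, via lithium enolate 7 (not isolated)
Conditions: LDA, THF, −78 °C; then 2,6-di-tert-butyl-4-methylphenol, −78 °C
Reagents that add atoms: none
Why: Deprotonation to the planar enolate 7 followed by kinetic protonation with a hindered phenol, which should deliver the proton anti to the C7 vinyl group (the face iodomethane used) and so leave the methyl cis to vinyl, i.e. 11R.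

Step 5
Reactants: 8 (3R,4S,5S)-5-{[(tert-butyldiphenylsilyl)oxy]methyl}-3-methyl-4-vinyldihydrofuran-2(3H)-one
Product: 9 (3R,4S,5S)-5-(hydroxymethyl)-3-methyl-4-vinyldihydrofuran-2(3H)-one
Conditions: TBAF, AcOH, THF, 0 °C → rt
Reagents that add atoms: none
Why: Fluoride cleavage of the silyl ether, buffered with acetic acid so that the base-labile C11 centre is not equilibrated.

Step 6
Reactants: 9 (3R,4S,5S)-5-(hydroxymethyl)-3-methyl-4-vinyldihydrofuran-2(3H)-one
Product: 10 (2S,3S,4R)-4-methyl-5-oxo-3-vinyltetrahydrofuran-2-carbaldehyde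
Conditions: DMP, CH2Cl2, 0 °C → rt; used crude
Reagents that add atoms: none
Why: Dess–Martin oxidation of the primary alcohol to the C5 aldehyde under near-neutral conditions that should not epimerise the adjacent C6 centre.

Step 7
Reactants: 10 (2S,3S,4R)-4-methyl-5-oxo-3-vinyltetrahydrofuran-2-carbaldehyde
Product: 11 (3R,4S,5S)-5-[(Z)-2-iodoprop-1-en-1-yl]-3-methyl-4-vinyldihydrofuran-2(3H)-one
Conditions: EtPPh3I, n-BuLi, THF, 0 °C → rt; I2, −78 °C; NaHMDS, −20 °C; then 10, −78 °C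
Reagents that add atoms: ethyltriphenylphosphonium iodide, CC[P+](c1ccccc1)(c1ccccc1)c1ccccc1.[I-]; iodine, II
Why: Stork–Zhao-type Wittig reaction of (1-iodoethylidene)triphenylphosphorane, whose kinetic cis-oxaphosphetane should give the (Z)-iodoalkene with iodine cis to C6, bringing in C4 and C15 and fixing the C4=C5 geometry.

Step 8
Reactants: 11 (3R,4S,5S)-5-[(Z)-2-iodoprop-1-en-1-yl]-3-methyl-4-vinyldihydrofuran-2(3H)-one; 12 3-[(tert-butyldimethylsilyl)oxy]propanal
Product: 14 (3R,4S,5S)-5-[(1Z)-5-[(tert-butyldimethylsilyl)oxy]-3-hydroxy-2-methylpent-1-en-1-yl]-3-methyl-4-vinyldihydrofuran-2(3H)-one (mixture of C3 epimers), via alkenylchromium(III) species 13 (not isolated)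
Conditions: CrCl2, NiCl2 (2 mol %), DMSO, rt
Reagents that add atoms: none
Why: Intermolecular Nozaki–Hiyama–Kishi coupling, which forms C3–C4 with retention of the Z geometry and leaves the lactone and silyl ether alone; the C3 epimer mixture is of no consequence because step 9 oxidises it.

Step 9
Reactants: 14 (3R,4S,5S)-5-[(1Z)-5-[(tert-butyldimethylsilyl)oxy]-3-hydroxy-2-methylpent-1-en-1-yl]-3-methyl-4-vinyldihydrofuran-2(3H)-one
Product: 15 (3R,4S,5S)-5-[(1Z)-5-[(tert-butyldimethylsilyl)oxy]-2-methyl-3-oxopent-1-en-1-yl]-3-methyl-4-vinyldihydrofuran-2(3H)-one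
Conditions: DMP, CH2Cl2, 0 °C → rt
Reagents that add atoms: none
Why: Dess–Martin oxidation of the allylic alcohol to the (Z)-enone under non-basic conditions that should neither isomerise the alkene nor eliminate the β-silyloxy group.

Step 10
Reactants: 15 (3R,4S,5S)-5-[(1Z)-5-[(tert-butyldimethylsilyl)oxy]-2-methyl-3-oxopent-1-en-1-yl]-3-methyl-4-vinyldihydrofuran-2(3H)-one
Product: 16 (3R,4S,5S)-5-[(1Z,3S)-5-[(tert-butyldimethylsilyl)oxy]-3-hydroxy-2-methylpent-1-en-1-yl]-3-methyl-4-vinyldihydrofuran-2(3H)-one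
Conditions: (R)-Me-CBS (0.2 equiv), catecholborane, toluene, −78 °C; MeOH
Reagents that add atoms: none
Why: Corey–Bakshi–Shibata reduction in which the alkenyl group acts as the large substituent, so the (R)-oxazaborolidine should deliver hydride to the face that gives the 3S alcohol; catecholborane at −78 °C should leave the vinyl group and the lactone untouched.

Step 11
Reactants: 16 (3R,4S,5S)-5-[(1Z,3S)-5-[(tert-butyldimethylsilyl)oxy]-3-hydroxy-2-methylpent-1-en-1-yl]-3-methyl-4-vinyldihydrofuran-2(3H)-one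
Product: 17 (3R,4S,5S)-5-[(1Z,3S)-3,5-bis[(tert-butyldimethylsilyl)oxy]-2-methylpent-1-en-1-yl]-3-methyl-4-vinyldihydrofuran-2(3H)-one
Conditions: TBSOTf, 2,6-lutidine, CH2Cl2, −78 → 0 °C
Reagents that add atoms: tert-butyldimethylsilyl trifluoromethanesulfonate, CC(C)(C)[Si](C)(C)OS(=O)(=O)C(F)(F)F
Why: Silyl triflate silylation of the hindered secondary allylic alcohol, which masks O3 through the Wittig and Ni/Cr steps.

Step 12
Reactants: 17 (3R,4S,5S)-5-[(1Z,3S)-3,5-bis[(tert-butyldimethylsilyl)oxy]-2-methylpent-1-en-1-yl]-3-methyl-4-vinyldihydrofuran-2(3H)-one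
Product: 18 (3R,4S,5S)-5-[(1Z,3S)-3-[(tert-butyldimethylsilyl)oxy]-5-hydroxy-2-methylpent-1-en-1-yl]-3-methyl-4-vinyldihydrofuran-2(3H)-one
Conditions: HF·pyridine, pyridine, THF, 0 °C
Reagents that add atoms: none
Why: Selective desilylation, since the unhindered primary TBS ether at C1 should be cleaved much faster by buffered HF·pyridine than the secondary allylic TBS ether at C3.

Step 13
Reactants: 18 (3R,4S,5S)-5-[(1Z,3S)-3-[(tert-butyldimethylsilyl)oxy]-5-hydroxy-2-methylpent-1-en-1-yl]-3-methyl-4-vinyldihydrofuran-2(3H)-one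
Product: 19 (3S,4Z)-3-[(tert-butyldimethylsilyl)oxy]-4-methyl-5-[(2S,3S,4R)-4-methyl-5-oxo-3-vinyltetrahydrofuran-2-yl]pent-4-enal
Conditions: DMP, pyridine, CH2Cl2, 0 °C → rt
Reagents that add atoms: none
Why: Buffered Dess–Martin oxidation of the primary alcohol to the C1 aldehyde without β-elimination of the silyloxy group.

Step 14
Reactants: 19 (3S,4Z)-3-[(tert-butyldimethylsilyl)oxy]-4-methyl-5-[(2S,3S,4R)-4-methyl-5-oxo-3-vinyltetrahydrofuran-2-yl]pent-4-enal
Product: 20 (3R,4S,5S)-5-[(1Z,3S,5Z)-3-[(tert-butyldimethylsilyl)oxy]-6-iodo-2-methylhepta-1,5-dien-1-yl]-3-methyl-4-vinyldihydrofuran-2(3H)-one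
Conditions: EtPPh3I, n-BuLi, THF, 0 °C → rt; I2, −78 °C; NaHMDS, −20 °C; then 19, −78 °C
Reagents that add atoms: ethyltriphenylphosphonium iodide, CC[P+](c1ccccc1)(c1ccccc1)c1ccccc1.[I-]; iodine, II
Why: Second Stork–Zhao-type Wittig reaction, which should give the (Z)-iodoalkene with iodine cis to C2, bringing in C10 and C14 with the geometry the ring closure will retain; a β-silyloxy aldehyde is a standard substrate for this ylide.

Step 15
Reactants: 20 (3R,4S,5S)-5-[(1Z,3S,5Z)-3-[(tert-butyldimethylsilyl)oxy]-6-iodo-2-methylhepta-1,5-dien-1-yl]-3-methyl-4-vinyldihydrofuran-2(3H)-one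
Product: 22 (3R,4S,5S)-5-[(1Z,3S,5Z)-3-[(tert-butyldimethylsilyl)oxy]-6-iodo-2-methylhepta-1,5-dien-1-yl]-4-(2-hydroxyethyl)-3-methyldihydrofuran-2(3H)-one, via B-alkyl-9-BBN adduct 21 (not isolated)
Conditions: 9-BBN, THF, 0 °C → rt; aq. NaOAc, 30 % H2O2, 0 °C → rt
Reagents that add atoms: hydrogen peroxide, OO
Why: Anti-Markovnikov hydroboration–oxidation, in which 9-BBN should react with the monosubstituted vinyl group far faster than with the two trisubstituted alkenes or the iodoalkene, and acetate-buffered peroxide spares the lactone and the silyl ether.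

Step 16
Reactants: 22 (3R,4S,5S)-5-[(1Z,3S,5Z)-3-[(tert-butyldimethylsilyl)oxy]-6-iodo-2-methylhepta-1,5-dien-1-yl]-4-(2-hydroxyethyl)-3-methyldihydrofuran-2(3H)-one
Product: 23 2-[(2S,3S,4R)-2-[(1Z,3S,5Z)-3-[(tert-butyldimethylsilyl)oxy]-6-iodo-2-methylhepta-1,5-dien-1-yl]-4-methyl-5-oxotetrahydrofuran-3-yl]acetaldehyde (seco iodo-aldehyde)
Conditions: DMP, pyridine, CH2Cl2, 0 °C → rt
Reagents that add atoms: none
Why: Dess–Martin oxidation of the primary alcohol to the C9 aldehyde; the lactone is already closed, so O6 cannot form a lactol with the new aldehyde.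

Step 17
Reactants: 23 2-[(2S,3S,4R)-2-[(1Z,3S,5Z)-3-[(tert-butyldimethylsilyl)oxy]-6-iodo-2-methylhepta-1,5-dien-1-yl]-4-methyl-5-oxotetrahydrofuran-3-yl]acetaldehyde
Product: 25 (3R,3aS,5R,6Z,9S,10Z,11aS)-9-[(tert-butyldimethylsilyl)oxy]-5-hydroxy-3,6,10-trimethyl-3a,4,5,8,9,11a-hexahydrocyclodeca[b]furan-2(3H)-one (germacrane: 3-O-TBS, 9R-OH), via alkenylchromium(III) species 24 (not isolated)
Conditions: CrCl2 (10 equiv), NiCl2 (5 mol %), degassed DMSO, rt; 23 added slowly to ca. 2 mM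
Reagents that add atoms: none
Why: Ni(0), formed from NiCl2 by CrCl2, inserts into the C10–I bond with retention of the Z geometry, the alkenyl group passes to Cr(III) to give 24, and 24 adds 1,2 to the C9 aldehyde, the chromium alkoxide being hydrolysed on work-up; this is an intramolecular Nozaki–Hiyama–Kishi reaction, the closest known type being Ni/Cr closures of nine- to fourteen-membered rings from iodoalkene aldehydes. The ten-membered carbocycle closes by a 10-exo-trig addition of C10 to the C9 carbonyl; the two Z alkenes and the trans-fused lactone fold the chain so that C9 and C10 lie on the same side, and slow addition at high dilution keeps the reaction intramolecular. The new C9 centre is under substrate control: C8 is held by the C7 stereocentre and the rigid lactone, so the aldehyde should react with its oxygen turned to the outside of the forming ring, away from the C14 methyl, which exposes its Si face to C10 and gives the 9R alcohol. The step needs chemoselectivity for the iodoalkene and the aldehyde, which the organochromium reagent secures because it does not add to the lactone, the silyl ether or the alkenes, and there is no β-leaving group next to C10.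

Step 18
Reactants: 25 (3R,3aS,5R,6Z,9S,10Z,11aS)-9-[(tert-butyldimethylsilyl)oxy]-5-hydroxy-3,6,10-trimethyl-3a,4,5,8,9,11a-hexahydrocyclodeca[b]furan-2(3H)-one
Product: 26 (3R,3aS,5R,6Z,9S,10Z,11aS)-5,9-dihydroxy-3,6,10-trimethyl-3a,4,5,8,9,11a-hexahydrocyclodeca[b]furan-2(3H)-one (germacrane 3S,9R-diol)
Conditions: TBAF, AcOH, THF, 0 °C → rt
Reagents that add atoms: none
Why: Fluoride cleavage of the C3 silyl ether, buffered with acetic acid to protect the lactone and its C11 centre.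

Step 19
Reactants: 26 (3R,3aS,5R,6Z,9S,10Z,11aS)-5,9-dihydroxy-3,6,10-trimethyl-3a,4,5,8,9,11a-hexahydrocyclodeca[b]furan-2(3H)-one
Product: 27 (3R,3aS,5R,6Z,9S,10Z,11aS)-3,6,10-trimethyl-2-oxo-2,3,3a,4,5,8,9,11a-octahydrocyclodeca[b]furan-5,9-diyl diacetate (CNP0226482.4)
Conditions: Ac2O, pyridine, DMAP (cat.), CH2Cl2, rt
Reagents that add atoms: acetic anhydride, CC(=O)OC(C)=O
Why: DMAP-catalysed acetylation of both secondary allylic alcohols with retention at C3 and C9, giving the target.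

**Compound list**

1 | (S)-5-(hydroxymethyl)furan-2(5H)-one | O=C1C=C[C@@H](CO)O1 | starting material
2 | (S)-5-{[(tert-butyldiphenylsilyl)oxy]methyl}furan-2(5H)-one | O=C1C=C[C@@H](CO[Si](c2ccccc2)(c2ccccc2)C(C)(C)C)O1 | intermediate
3 | trimethylsilyl ketene acetal of 4, tert-butyl{[(2S,3S)-5-[(trimethylsilyl)oxy]-3-vinyl-2,3-dihydrofuran-2-yl]methoxy}diphenylsilane | C=C[C@@H]1[C@@H](CO[Si](c2ccccc2)(c2ccccc2)C(C)(C)C)OC(O[Si](C)(C)C)=C1 | intermediate (not isolated)
4 | (4R,5S)-5-{[(tert-butyldiphenylsilyl)oxy]methyl}-4-vinyldihydrofuran-2(3H)-one | C=C[C@@H]1[C@@H](CO[Si](c2ccccc2)(c2ccccc2)C(C)(C)C)OC(=O)C1 | intermediate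
5 | lithium enolate of 4 | C=C[C@@H]1[C@@H](CO[Si](c2ccccc2)(c2ccccc2)C(C)(C)C)OC(O[Li])=C1 | intermediate (not isolated)
6 | (3S,4S,5S)-5-{[(tert-butyldiphenylsilyl)oxy]methyl}-3-methyl-4-vinyldihydrofuran-2(3H)-one (methyl trans to vinyl) | C=C[C@@H]1[C@@H](CO[Si](c2ccccc2)(c2ccccc2)C(C)(C)C)OC(=O)[C@H]1C | intermediate
7 | lithium enolate of 6 | C=C[C@@H]1[C@@H](CO[Si](c2ccccc2)(c2ccccc2)C(C)(C)C)OC(O[Li])=C1C | intermediate (not isolated)
8 | (3R,4S,5S)-5-{[(tert-butyldiphenylsilyl)oxy]methyl}-3-methyl-4-vinyldihydrofuran-2(3H)-one (methyl cis to vinyl) | C=C[C@@H]1[C@@H](CO[Si](c2ccccc2)(c2ccccc2)C(C)(C)C)OC(=O)[C@@H]1C | intermediate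
9 | (3R,4S,5S)-5-(hydroxymethyl)-3-methyl-4-vinyldihydrofuran-2(3H)-one | C=C[C@@H]1[C@@H](CO)OC(=O)[C@@H]1C | intermediate
10 | (2S,3S,4R)-4-methyl-5-oxo-3-vinyltetrahydrofuran-2-carbaldehyde | C=C[C@@H]1[C@@H](C=O)OC(=O)[C@@H]1C | intermediate
11 | (3R,4S,5S)-5-[(Z)-2-iodoprop-1-en-1-yl]-3-methyl-4-vinyldihydrofuran-2(3H)-one | C=C[C@@H]1[C@@H](/C=C(/C)I)OC(=O)[C@@H]1C | intermediate
12 | 3-[(tert-butyldimethylsilyl)oxy]propanal | O=CCCO[Si](C)(C)C(C)(C)C | starting material
13 | alkenylchromium(III) dichloride from 11 (Cr in place of I) | C=C[C@@H]1[C@@H](/C=C(/C)[Cr](Cl)Cl)OC(=O)[C@@H]1C | intermediate (not isolated)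
14 | (3R,4S,5S)-5-[(1Z)-5-[(tert-butyldimethylsilyl)oxy]-3-hydroxy-2-methylpent-1-en-1-yl]-3-methyl-4-vinyldihydrofuran-2(3H)-one, C3 epimers | C=C[C@@H]1[C@@H](/C=C(/C)C(O)CCO[Si](C)(C)C(C)(C)C)OC(=O)[C@@H]1C | intermediate
15 | (3R,4S,5S)-5-[(1Z)-5-[(tert-butyldimethylsilyl)oxy]-2-methyl-3-oxopent-1-en-1-yl]-3-methyl-4-vinyldihydrofuran-2(3H)-one | C=C[C@@H]1[C@@H](/C=C(/C)C(=O)CCO[Si](C)(C)C(C)(C)C)OC(=O)[C@@H]1C | intermediate
16 | (3R,4S,5S)-5-[(1Z,3S)-5-[(tert-butyldimethylsilyl)oxy]-3-hydroxy-2-methylpent-1-en-1-yl]-3-methyl-4-vinyldihydrofuran-2(3H)-one | C=C[C@@H]1[C@@H](/C=C(/C)[C@@H](O)CCO[Si](C)(C)C(C)(C)C)OC(=O)[C@@H]1C | intermediate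
17 | (3R,4S,5S)-5-[(1Z,3S)-3,5-bis[(tert-butyldimethylsilyl)oxy]-2-methylpent-1-en-1-yl]-3-methyl-4-vinyldihydrofuran-2(3H)-one | C=C[C@@H]1[C@@H](/C=C(/C)[C@@H](O[Si](C)(C)C(C)(C)C)CCO[Si](C)(C)C(C)(C)C)OC(=O)[C@@H]1C | intermediate
18 | (3R,4S,5S)-5-[(1Z,3S)-3-[(tert-butyldimethylsilyl)oxy]-5-hydroxy-2-methylpent-1-en-1-yl]-3-methyl-4-vinyldihydrofuran-2(3H)-one | C=C[C@@H]1[C@@H](/C=C(/C)[C@@H](O[Si](C)(C)C(C)(C)C)CCO)OC(=O)[C@@H]1C | intermediate
19 | (3S,4Z)-3-[(tert-butyldimethylsilyl)oxy]-4-methyl-5-[(2S,3S,4R)-4-methyl-5-oxo-3-vinyltetrahydrofuran-2-yl]pent-4-enal | C=C[C@@H]1[C@@H](/C=C(/C)[C@@H](O[Si](C)(C)C(C)(C)C)CC=O)OC(=O)[C@@H]1C | intermediate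
20 | (3R,4S,5S)-5-[(1Z,3S,5Z)-3-[(tert-butyldimethylsilyl)oxy]-6-iodo-2-methylhepta-1,5-dien-1-yl]-3-methyl-4-vinyldihydrofuran-2(3H)-one | C=C[C@@H]1[C@@H](/C=C(/C)[C@@H](O[Si](C)(C)C(C)(C)C)C/C=C(/C)I)OC(=O)[C@@H]1C | intermediate
21 | B-alkyl-9-borabicyclo[3.3.1]nonane adduct of 20 (boron on C9) | B1(CC[C@@H]3[C@@H](/C=C(/C)[C@@H](O[Si](C)(C)C(C)(C)C)C/C=C(/C)I)OC(=O)[C@@H]3C)C2CCCC1CCC2 | intermediate (not isolated)
22 | (3R,4S,5S)-5-[(1Z,3S,5Z)-3-[(tert-butyldimethylsilyl)oxy]-6-iodo-2-methylhepta-1,5-dien-1-yl]-4-(2-hydroxyethyl)-3-methyldihydrofuran-2(3H)-one | OCC[C@@H]1[C@@H](/C=C(/C)[C@@H](O[Si](C)(C)C(C)(C)C)C/C=C(/C)I)OC(=O)[C@@H]1C | intermediate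
23 | 2-[(2S,3S,4R)-2-[(1Z,3S,5Z)-3-[(tert-butyldimethylsilyl)oxy]-6-iodo-2-methylhepta-1,5-dien-1-yl]-4-methyl-5-oxotetrahydrofuran-3-yl]acetaldehyde | O=CC[C@@H]1[C@@H](/C=C(/C)[C@@H](O[Si](C)(C)C(C)(C)C)C/C=C(/C)I)OC(=O)[C@@H]1C | intermediate
24 | alkenylchromium(III) dichloride from 23 (Cr on C10 in place of I) | O=CC[C@@H]1[C@@H](/C=C(/C)[C@@H](O[Si](C)(C)C(C)(C)C)C/C=C(/C)[Cr](Cl)Cl)OC(=O)[C@@H]1C | intermediate (not isolated)
25 | (3R,3aS,5R,6Z,9S,10Z,11aS)-9-[(tert-butyldimethylsilyl)oxy]-5-hydroxy-3,6,10-trimethyl-3a,4,5,8,9,11a-hexahydrocyclodeca[b]furan-2(3H)-one | CC(C)(C)[Si](C)(C)O[C@H]1C/C=C(/C)[C@H](O)C[C@@H]2[C@@H](/C=C\1C)OC(=O)[C@@H]2C | intermediate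
26 | (3R,3aS,5R,6Z,9S,10Z,11aS)-5,9-dihydroxy-3,6,10-trimethyl-3a,4,5,8,9,11a-hexahydrocyclodeca[b]furan-2(3H)-one | O[C@H]1C/C=C(/C)[C@H](O)C[C@@H]2[C@@H](/C=C\1C)OC(=O)[C@@H]2C | intermediate
27 | (3R,3aS,5R,6Z,9S,10Z,11aS)-3,6,10-trimethyl-2-oxo-2,3,3a,4,5,8,9,11a-octahydrocyclodeca[b]furan-5,9-diyl diacetate (germacrane 3S,6S,7S,9R,11R) | CC(=O)O[C@H]1C/C=C(/C)[C@H](OC(C)=O)C[C@@H]2[C@@H](/C=C\1C)OC(=O)[C@@H]2C | target

**Step count**

Total: 19 steps. Longest linear sequence: 19 steps (1 → 27); 12 enters as a purchased reagent in step 8.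

**Steps most likely to fail, with fallbacks**

Step 17. The ring closure may take place on the Re face of the C9 aldehyde (or on both faces), because the preference for the Si face rests only on the conformation imposed by C7 and the lactone. The fallback sets out from 23 and returns at 25. The cyclisation is run as described and is then expected to give mainly (3R,3aS,5S,6Z,9S,10Z,11aS)-9-[(tert-butyldimethylsilyl)oxy]-5-hydroxy-3,6,10-trimethyl-3a,4,5,8,9,11a-hexahydrocyclodeca[b]furan-2(3H)-one F1, the 9S epimer. The epimer mixture is oxidised with DMP/pyridine in CH2Cl2 to the macrocyclic C9 ketone ((Z)-enone) F2. F2 is reduced with (S)-Me-CBS and catecholborane in toluene at −78 °C, where the C10 alkenyl group is the large substituent, so reagent control should give the 9R alcohol 25.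

Step 4. Protonation of enolate 7 may be poorly face-selective, since the C6 silyloxymethyl group lies on the face the proton must use, and any equilibration drifts back to the trans-methyl lactone 6. The fallback sets out from 6 and returns at 8, replacing the ionic protonation by a radical hydrogen-atom transfer. Enolate 7 (LDA, THF, −78 °C) is quenched with PhSeBr to give (4R,5S)-5-{[(tert-butyldiphenylsilyl)oxy]methyl}-3-methyl-3-(phenylselanyl)-4-vinyldihydrofuran-2(3H)-one F3 (either C3 epimer serves). F3 is reduced with Bu3SnH and Et3B/air in toluene at −78 °C; the planar tertiary α-lactone radical should take its hydrogen from the bulky stannane on the face away from the C7 vinyl group, giving 8.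

Step 7. The basic iodo-ylide may enolise the α-acyloxy aldehyde 10 (loss of C6 integrity) or give a poor Z:E ratio. The fallback sets out from 10 and returns at 18, building C4=C5 with a much less basic phosphonate anion and C3 by an auxiliary-controlled aldol.

- 10 is treated with ethyl 2-[bis(2,2,2-trifluoroethoxy)phosphoryl]propanoate, KHMDS and 18-crown-6 in THF at −78 °C (Still–Gennari olefination) to give ethyl (2Z)-2-methyl-3-[(2S,3S,4R)-4-methyl-5-oxo-3-vinyltetrahydrofuran-2-yl]prop-2-enoate F4.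
- DIBAL-H (CH2Cl2, −78 °C) reduces ester and lactone to (2Z)-3-[(2S,3S,4R)-5-hydroxy-4-methyl-3-vinyltetrahydrofuran-2-yl]-2-methylprop-2-en-1-ol F5 (lactol anomers).
- Ag2CO3 on Celite (benzene, reflux) should oxidise the lactol first and then the allylic alcohol, so that O6 is locked in the lactone before the enal appears, giving (2Z)-2-methyl-3-[(2S,3S,4R)-4-methyl-5-oxo-3-vinyltetrahydrofuran-2-yl]prop-2-enal F6.
- The chlorotitanium enolate of (R)-3-acetyl-4-isopropyl-1,3-thiazolidine-2-thione (made from the commercial thiazolidinethione and acetyl chloride; TiCl4, i-Pr2NEt, CH2Cl2, −78 °C; Nagao-type acetate aldol through the chelated chair) should add to F6 to give the (3S)-aldol, the N-(3-hydroxyacyl)thiazolidinethione F7.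
- F7 is silylated (TBSOTf, 2,6-lutidine) to its TBS ether F8.
- NaBH4 (THF/EtOH, 0 °C) should remove the auxiliary from F8 without touching the lactone, giving 18.

**Further compounds**

F1 | step 17 | (3R,3aS,5S,6Z,9S,10Z,11aS)-9-[(tert-butyldimethylsilyl)oxy]-5-hydroxy-3,6,10-trimethyl-3a,4,5,8,9,11a-hexahydrocyclodeca[b]furan-2(3H)-one (9S epimer of 25) | CC(C)(C)[Si](C)(C)O[C@H]1C/C=C(/C)[C@@H](O)C[C@@H]2[C@@H](/C=C\1C)OC(=O)[C@@H]2C
F2 | step 17 | (3R,3aS,6Z,9S,10Z,11aS)-9-[(tert-butyldimethylsilyl)oxy]-3,6,10-trimethyl-3a,4,8,9-tetrahydrocyclodeca[b]furan-2,5(3H,11aH)-dione (C9 ketone) | CC(C)(C)[Si](C)(C)O[C@H]1C/C=C(/C)C(=O)C[C@@H]2[C@@H](/C=C\1C)OC(=O)[C@@H]2C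
F3 | step 4 | (4R,5S)-5-{[(tert-butyldiphenylsilyl)oxy]methyl}-3-methyl-3-(phenylselanyl)-4-vinyldihydrofuran-2(3H)-one (C3 epimers) | C=C[C@@H]1[C@@H](CO[Si](c2ccccc2)(c2ccccc2)C(C)(C)C)OC(=O)C1(C)[Se]c1ccccc1
F4 | step 7 | ethyl (2Z)-2-methyl-3-[(2S,3S,4R)-4-methyl-5-oxo-3-vinyltetrahydrofuran-2-yl]prop-2-enoate | C=C[C@@H]1[C@@H](/C=C(/C)C(=O)OCC)OC(=O)[C@@H]1C
F5 | step 7 | (2Z)-3-[(2S,3S,4R)-5-hydroxy-4-methyl-3-vinyltetrahydrofuran-2-yl]-2-methylprop-2-en-1-ol (lactol anomers) | C=C[C@@H]1[C@@H](/C=C(/C)CO)OC(O)[C@@H]1C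
F6 | step 7 | (2Z)-2-methyl-3-[(2S,3S,4R)-4-methyl-5-oxo-3-vinyltetrahydrofuran-2-yl]prop-2-enal | C=C[C@@H]1[C@@H](/C=C(/C)C=O)OC(=O)[C@@H]1C
F7 | step 7 | (3R,4S,5S)-5-[(1Z,3S)-3-hydroxy-5-[(4R)-4-isopropyl-2-thioxo-1,3-thiazolidin-3-yl]-2-methyl-5-oxopent-1-en-1-yl]-3-methyl-4-vinyldihydrofuran-2(3H)-one | C=C[C@@H]1[C@@H](/C=C(/C)[C@@H](O)CC(=O)N2[C@H](C(C)C)CSC2=S)OC(=O)[C@@H]1C
F8 | step 7 | (3R,4S,5S)-5-[(1Z,3S)-3-[(tert-butyldimethylsilyl)oxy]-5-[(4R)-4-isopropyl-2-thioxo-1,3-thiazolidin-3-yl]-2-methyl-5-oxopent-1-en-1-yl]-3-methyl-4-vinyldihydrofuran-2(3H)-one | C=C[C@@H]1[C@@H](/C=C(/C)[C@@H](O[Si](C)(C)C(C)(C)C)CC(=O)N2[C@H](C(C)C)CSC2=S)OC(=O)[C@@H]1C
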